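**Retrosynthetic overview**
1. Target ⇐ C9 acetylation and 12‑O‑silyl removal ⇐ γ‑lactone, C4 acetate and Z‑C5=C6 made together by a palladium‑mediated trans‑1,4‑acetoxylactonization (C7–O and C4–O bonds) of a ten‑membered (4Z,6Z)‑diene β‑hydroxy acid.
2. Diene acid ⇐ semi‑hydrogenation and chelation‑controlled propionate aldol (C8–C17) on a cyclic α‑hydroxy ynone ⇐ ten‑membered ring closed at C7–C8 by CrCl2‑mediated addition of an iodoalkyne to an α‑hydroxy aldehyde.
3. Acyclic precursor ⇐ C2 arm built by allylation, ozonolysis, Z‑selective iodo‑olefination and Sonogashira coupling; the C8–C9 arm is carried as the glyceraldehyde acetonide.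
4. Ring A ⇐ Diels–Alder reaction of a 1,3‑bis(silyloxy)pentadiene with the (S)‑glyceraldehyde‑derived (E)‑2‑methyl enal, then C11 epimerisation by kinetic protonation and Evans–Tishchenko reduction (sets C12, installs 14‑OAc).
5. Ring order: cyclohexane (ring A) first, then the ten‑membered carbocycle, last the γ‑lactone.

Assumption: atom labels C1–C20 are briarane positions (C15 = methyl on C1, C16 = methyl on C5, C20 = methyl on C11, C17/C18/C19 = lactone CH, its methyl and the carbonyl). "Target configuration" means the spatial arrangement of the target, which is (1R,2R,4R,5Z,7S,8S,9R,10S,11R,12S,14S,17R). Compound 5 is bought as the (S)‑aldehyde.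

**Step 1**
Reactants: 1 pent‑1‑yn‑3‑ol
Product: 2 pent‑1‑yn‑3‑one
Conditions: IBX, EtOAc, 75 °C
Reagents that add atoms: none
Why: IBX oxidation of a secondary propargylic alcohol to the ynone; no stereocentre is involved.

**Step 2**
Reactants: 2 pent‑1‑yn‑3‑one
Product: 4 (1E,3Z)‑1,3‑bis(tert‑butyldimethylsilyloxy)penta‑1,3‑diene, via silyloxy enone 3 (not isolated)
Conditions: tBuMe2SiOH, DABCO (10 mol%), CH2Cl2, 0 °C; then tBuMe2SiOTf, Et3N, 0 °C
Reagents that add atoms: tert‑butyldimethylsilanol CC(C)(C)[Si](C)(C)O; tert‑butyldimethylsilyl triflate CC(C)(C)[Si](C)(C)OS(=O)(=O)C(F)(F)F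
Why: amine‑catalysed oxa‑Michael addition of the silanol to the ynone gives the (E)‑β‑silyloxy enone, and soft enolisation/O‑silylation of the ethyl ketone gives the (Z)‑enol ether, i.e. a Danishefsky‑type diene with both terminal substituents "outside".

**Step 3**
Reactants: 5 (S)‑2,2‑dimethyl‑1,3‑dioxolane‑4‑carbaldehyde
Product: 6 (E)‑3‑[(4R)‑2,2‑dimethyl‑1,3‑dioxolan‑4‑yl]‑2‑methylprop‑2‑enal
Conditions: Ph3P=C(CH3)CHO, toluene, 80 °C
Reagents that add atoms: 2‑(triphenylphosphoranylidene)propanal CC(C=O)=P(c1ccccc1)(c1ccccc1)c1ccccc1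
Why: Wittig olefination with a stabilised ylide gives the (E)‑enal and leaves the acetonide stereocentre (future C9) untouched.

**Step 4**
Reactants: 6 (E)‑3‑[(4R)‑2,2‑dimethyl‑1,3‑dioxolan‑4‑yl]‑2‑methylprop‑2‑enal; 4 (1E,3Z)‑1,3‑bis(tert‑butyldimethylsilyloxy)penta‑1,3‑diene
Product: 7 ring A cycloadduct aldehyde
Conditions: toluene, BHT (cat.), 120 °C, sealed tube
Reagents that add atoms: none
Why: thermal normal‑demand Diels–Alder reaction forming ring A; the nucleophilic diene terminus (C11) bonds to the enal β‑carbon (C10), the endo formyl group ends up cis to 14‑O and to the C11 methyl, and the diene adds anti to the dioxolane CH2 in the A(1,3)‑locked conformer (C9–H eclipsing the C1 methyl), so C1, C10 and C14 are set from the glyceraldehyde centre (C11 is formed epimeric and corrected in step 7).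

**Step 5**
Reactants: 7 ring A cycloadduct aldehyde
Product: 8 ring A homoallylic alcohol
Conditions: allylB(pin), (R)‑TRIP phosphoric acid (5 mol%), 4 Å MS, toluene, −30 °C
Reagents that add atoms: allylboronic acid pinacol ester C=CCB1OC(C)(C)C(C)(C)O1
Why: chiral‑phosphoric‑acid‑catalysed allylboration through a chair transition state; catalyst control, reinforced by Felkin–Anh attack anti to the C14 branch of the α‑quaternary aldehyde, sets C2 (R).

**Step 6**
Reactants: 8 ring A homoallylic alcohol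
Product: 9 ring A keto diol (11‑epi)
Conditions: HF·pyridine, pyridine, THF, 0 °C → rt
Reagents that add atoms: none
Why: fluoride‑mediated cleavage of the silyl enol ether (to the C12 ketone) and of the C14 silyl ether; the buffered medium leaves the acetonide and the β‑hydroxy ketone intact.

**Step 7**
Reactants: 9 ring A keto diol (11‑epi)
Product: 10 ring A keto diol (target configuration at C11)
Conditions: LiN(iPr)2 (3.5 equiv), THF, −78 → −30 °C; then AcOH, −78 °C
Reagents that add atoms: none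
Why: deprotonation/kinetic reprotonation; the C14 alkoxide steers enolisation away from C13 to the C11=C12 enolate (no β‑elimination from an oxido dianion), and the proton enters from the less hindered face anti to C9 and the C1 methyl, giving the C11 epimer with C20 cis to C9.

**Step 8**
Reactants: 10 ring A keto diol (target configuration at C11)
Product: 11 ring A 14‑acetate 2,12‑diol
Conditions: CH3CHO (6 equiv), SmI2 (0.3 equiv), THF, −10 °C
Reagents that add atoms: acetaldehyde CC=O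
Why: Evans–Tishchenko reduction; intramolecular hydride transfer within the samarium‑bound hemiacetal at O14 delivers H to C12 from the face of O14, giving the 1,3‑anti diol (12S) with the acetate already on O14.

**Step 9**
Reactants: 11 ring A 14‑acetate 2,12‑diol
Product: 13 ring A 2,14‑diacetate 12‑silyl ether, via monosilyl ether 12 (not isolated)
Conditions: tBuMe2SiCl, imidazole, DMF, 0 °C → rt; then Ac2O, DMAP, Et3N, rt
Reagents that add atoms: tert‑butyldimethylsilyl chloride CC(C)(C)[Si](C)(C)Cl; acetic anhydride CC(=O)OC(C)=O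
Why: selective silylation of the ring carbinol at C12 (C2–OH is flanked by the quaternary C1 and reacts much more slowly), followed by DMAP‑catalysed acetylation of C2–OH.

**Step 10**
Reactants: 13 ring A 2,14‑diacetate 12‑silyl ether
Product: 15 C4 aldehyde, via ozonide 14 (not isolated)
Conditions: O3, CH2Cl2, −78 °C; then PPh3, −78 °C → rt
Reagents that add atoms: ozone [O-][O+]=O
Why: ozonolysis of the only alkene with reductive work‑up gives the β‑acetoxy aldehyde; no stereocentre is touched.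

**Step 11**
Reactants: 15 C4 aldehyde
Product: 16 (Z)‑vinyl iodide
Conditions: [Ph3PCH(I)CH3]I, NaN(SiMe3)2, THF, −78 → −20 °C
Reagents that add atoms: (1‑iodoethyl)triphenylphosphonium iodide CC(I)[P+](c1ccccc1)(c1ccccc1)c1ccccc1.[I-]
Why: Stork–Zhao‑type Wittig olefination with the α‑iodo ylide gives the (Z)‑2‑iodoalkene (iodine cis to C3), which fixes the later C4=C5 geometry; low temperature limits β‑elimination of the acetate.

**Step 12**
Reactants: 16 (Z)‑vinyl iodide
Product: 17 (Z)‑enyne silane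
Conditions: HC≡CSiMe3, PdCl2(PPh3)2 (5 mol%), CuI (10 mol%), iPr2NH, THF, rt
Reagents that add atoms: ethynyltrimethylsilane C#C[Si](C)(C)C
Why: Sonogashira coupling with retention of the alkene geometry installs C6 and C7.

**Step 13**
Reactants: 17 (Z)‑enyne silane
Product: 18 (Z)‑enyne iodoalkyne
Conditions: NIS, AgNO3 (10 mol%), acetone, rt, dark
Reagents that add atoms: N‑iodosuccinimide O=C1CCC(=O)N1I
Why: silver‑catalysed iododesilylation of the alkynylsilane gives the 1‑iodoalkyne needed for chromium insertion.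

**Step 14**
Reactants: 18 (Z)‑enyne iodoalkyne
Product: 19 iodoalkyne 8,9‑diol
Conditions: Zn(NO3)2·6H2O, MeCN, 50 °C
Reagents that add atoms: none
Why: mild Lewis‑acid hydrolysis of the terminal acetonide; silyl ether, acetates and iodoalkyne survive.

**Step 15**
Reactants: 19 iodoalkyne 8,9‑diol
Product: 20 iodoalkyne α‑hydroxy aldehyde
Conditions: TEMPO (10 mol%), NCS, Bu4NCl, CH2Cl2/aq. NaHCO3, 0 °C
Reagents that add atoms: none
Why: oxoammonium (TEMPO) oxidation is selective for the primary C8 alcohol over the secondary C9 alcohol; the aldehyde is used crude.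

**Step 16**
Reactants: 20 iodoalkyne α‑hydroxy aldehyde
Product: 21 ten‑membered enyne 8,9‑diol
Conditions: CrCl2 (8 equiv), NiCl2 (1 mol%), THF, 0.002 M, slow addition, rt
Reagents that add atoms: none
Why: Nozaki–Hiyama–Kishi‑type macrocyclisation (alkynylchromium addition to the aldehyde) closes the ten‑membered ring at C7–C8 under non‑basic conditions; the C8 carbinol forms as an epimer mixture that converges in step 17.

**Step 17**
Reactants: 21 ten‑membered enyne 8,9‑diol
Product: 22 ten‑membered α‑hydroxy ynone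
Conditions: MnO2 (activated, excess), CH2Cl2, rt
Reagents that add atoms: none
Why: MnO2 oxidises the propargylic C8 alcohol selectively and leaves the saturated C9 alcohol.

**Step 18**
Reactants: 22 ten‑membered α‑hydroxy ynone
Product: 23 alkyne β‑hydroxy acid
Conditions: EtCO2SiMe2tBu, LiN(iPr)2 (3.5 equiv), THF/DMPU, −78 °C; then 22, −78 °C; AcOH; aq. citric acid
Reagents that add atoms: tert‑butyldimethylsilyl propanoate CCC(=O)O[Si](C)(C)C(C)(C)C
Why: aldol addition of the lithium enolate (methyl cis to O–Li) to the ketone, 1,2 rather than conjugate; one equivalent forms the C9 lithium alkoxide, Cram‑chelate attack from the C9–H face sets C8, a Zimmerman–Traxler chair with the slim alkynyl group axial sets C17, and the silyl ester is hydrolysed on work‑up.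

**Step 19**
Reactants: 23 alkyne β‑hydroxy acid
Product: 24 (4Z,6Z)‑diene β‑hydroxy acid
Conditions: H2 (1 atm), Pd/CaCO3 poisoned with Pb(OAc)2, quinoline, EtOAc, rt
Reagents that add atoms: none
Why: Lindlar‑type syn semi‑hydrogenation of the ring alkyne gives the (Z)‑C6=C7 alkene and hence the cisoid ring diene.

**Step 20**
Reactants: 24 (4Z,6Z)‑diene β‑hydroxy acid
Product: 25 lactone 4‑acetate (9‑OH, 12‑silyl ether)
Conditions: Pd(OAc)2 (10 mol%), p‑benzoquinone (2 equiv), LiOAc, AcOH/acetone 1:4, chloride‑free, 25 °C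
Reagents that add atoms: acetic acid CC(=O)O
Why: Proposed new method: a chloride‑free Pd(OAc)2/benzoquinone trans‑1,4‑acetoxylactonization run for the first time on a ten‑membered, trisubstituted (Z,Z)‑1,3‑diene; the C19 carboxylate adds to C7 anti to divalent palladium from the face on which the medium ring holds C17 out of the C6=C7 plane (γ‑lactone with C6 trans to C9, setting C7), the anti‑configured π‑allyl over C4–C6 then takes acetate from the metal face at C4 (cis migration), so O4 ends up trans to O7 and C5=C6 is Z; the closest known reaction type is the palladium‑catalysed 1,4‑acetoxylactonization and 1,4‑diacetoxylation of cyclohexa‑ and cyclohepta‑1,3‑dienes, not yet shown on medium rings or trisubstituted dienes.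

**Step 21**
Reactants: 25 lactone 4‑acetate (9‑OH, 12‑silyl ether)
Product: 26 12‑O‑silyl target
Conditions: Ac2O, DMAP, pyridine, CH2Cl2, 0 °C → rt
Reagents that add atoms: acetic anhydride CC(=O)OC(C)=O
Why: DMAP‑catalysed acetylation of the secondary C9 alcohol; the tertiary C8 alcohol does not react under these conditions.

**Step 22**
Reactants: 26 12‑O‑silyl target
Product: 27 target CNP0183630.2
Conditions: HF·pyridine, pyridine, THF, 0 °C → rt
Reagents that add atoms: none
Why: fluoride desilylation of the C12 ether; acetates, lactone and the tertiary alcohol are stable to buffered HF.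

**Compound list**
1 | pent‑1‑yn‑3‑ol (racemic) | CCC(O)C#C | starting material
2 | pent‑1‑yn‑3‑one | CCC(=O)C#C | intermediate
3 | (E)‑1‑(tert‑butyldimethylsilyloxy)pent‑1‑en‑3‑one | CCC(=O)/C=C/O[Si](C)(C)C(C)(C)C | intermediate
4 | (1E,3Z)‑1,3‑bis(tert‑butyldimethylsilyloxy)penta‑1,3‑diene | C/C=C(\O[Si](C)(C)C(C)(C)C)/C=C/O[Si](C)(C)C(C)(C)C | intermediate
5 | (S)‑2,2‑dimethyl‑1,3‑dioxolane‑4‑carbaldehyde | O=C[C@@H]1COC(C)(C)O1 | starting material
6 | (E)‑3‑[(4R)‑2,2‑dimethyl‑1,3‑dioxolan‑4‑yl]‑2‑methylprop‑2‑enal | O=C/C(C)=C/[C@@H]1COC(C)(C)O1 | intermediate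
7 | (1R,2S,5S,6S)‑2,4‑bis(tert‑butyldimethylsilyloxy)‑6‑[(4R)‑2,2‑dimethyl‑1,3‑dioxolan‑4‑yl]‑1,5‑dimethylcyclohex‑3‑ene‑1‑carbaldehyde (ring A; CHO = C2, silyloxy carbons = C14 and C12, methyls on C1 and C11, dioxolane = C9/C8; C11 methyl cis to CHO, i.e. 11‑epi) | CC(C)(C)[Si](C)(C)O[C@H]1C=C(O[Si](C)(C)C(C)(C)C)[C@@H](C)[C@H]([C@@H]2COC(C)(C)O2)[C@@]1(C)C=O | intermediate
8 | homoallylic alcohol of 7: CHO replaced by (R)‑CH(OH)CH2CH=CH2 (C2–C4) | CC(C)(C)[Si](C)(C)O[C@H]1C=C(O[Si](C)(C)C(C)(C)C)[C@@H](C)[C@H]([C@@H]2COC(C)(C)O2)[C@@]1(C)[C@H](O)CC=C | intermediate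
9 | ring A keto diol: C12 ketone, free 14‑OH and 2‑OH, C11 methyl still cis to 14‑OH (11‑epi), allyl and acetonide intact | O[C@H]1CC(=O)[C@@H](C)[C@H]([C@@H]2COC(C)(C)O2)[C@@]1(C)[C@H](O)CC=C | intermediate
10 | C11 epimer of 9: C11 methyl cis to the C1 methyl and to C9 (target configuration at C1, C2, C9, C10, C11, C14) | O[C@H]1CC(=O)[C@H](C)[C@H]([C@@H]2COC(C)(C)O2)[C@@]1(C)[C@H](O)CC=C | intermediate
11 | ring A 14‑acetate: new 12‑OH trans to 14‑OAc and cis to the C11 methyl (12S), 2‑OH free | CC(=O)O[C@H]1C[C@H](O)[C@H](C)[C@H]([C@@H]2COC(C)(C)O2)[C@@]1(C)[C@H](O)CC=C | intermediate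
12 | 12‑O‑tert‑butyldimethylsilyl ether of 11 | CC(=O)O[C@H]1C[C@H](O[Si](C)(C)C(C)(C)C)[C@H](C)[C@H]([C@@H]2COC(C)(C)O2)[C@@]1(C)[C@H](O)CC=C | intermediate
13 | 2‑O‑acetate of 12 (2,14‑diacetate, 12‑silyl ether) | CC(=O)O[C@H]1C[C@H](O[Si](C)(C)C(C)(C)C)[C@H](C)[C@H]([C@@H]2COC(C)(C)O2)[C@@]1(C)[C@H](OC(C)=O)CC=C | intermediate
14 | secondary ozonide (1,2,4‑trioxolane) of the terminal alkene of 13, mixture at the new ring carbon | CC(=O)O[C@H]1C[C@H](O[Si](C)(C)C(C)(C)C)[C@H](C)[C@H]([C@@H]2COC(C)(C)O2)[C@@]1(C)[C@H](OC(C)=O)CC3OCOO3 | intermediate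
15 | C4 aldehyde: CH2CH=CH2 of 13 replaced by CH2CHO | CC(=O)O[C@H]1C[C@H](O[Si](C)(C)C(C)(C)C)[C@H](C)[C@H]([C@@H]2COC(C)(C)O2)[C@@]1(C)[C@H](OC(C)=O)CC=O | intermediate
16 | (Z)‑vinyl iodide: C3H2–C4H=C5(I)CH3, iodine cis to C3 | CC(=O)O[C@H]1C[C@H](O[Si](C)(C)C(C)(C)C)[C@H](C)[C@H]([C@@H]2COC(C)(C)O2)[C@@]1(C)[C@H](OC(C)=O)C/C=C(/C)I | intermediate
17 | (Z)‑enyne silane: iodine of 16 replaced by C≡C–SiMe3 (C6≡C7) | CC(=O)O[C@H]1C[C@H](O[Si](C)(C)C(C)(C)C)[C@H](C)[C@H]([C@@H]2COC(C)(C)O2)[C@@]1(C)[C@H](OC(C)=O)C/C=C(/C)C#C[Si](C)(C)C | intermediate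
18 | (Z)‑enyne iodoalkyne: SiMe3 of 17 replaced by iodine | CC(=O)O[C@H]1C[C@H](O[Si](C)(C)C(C)(C)C)[C@H](C)[C@H]([C@@H]2COC(C)(C)O2)[C@@]1(C)[C@H](OC(C)=O)C/C=C(/C)C#CI | intermediate
19 | iodoalkyne 8,9‑diol (acetonide of 18 removed; C9 R) | CC(=O)O[C@H]1C[C@H](O[Si](C)(C)C(C)(C)C)[C@H](C)[C@H]([C@@H](O)CO)[C@@]1(C)[C@H](OC(C)=O)C/C=C(/C)C#CI | intermediate
20 | iodoalkyne α‑hydroxy aldehyde (C8 aldehyde, free 9‑OH) | CC(=O)O[C@H]1C[C@H](O[Si](C)(C)C(C)(C)C)[C@H](C)[C@H]([C@@H](O)C=O)[C@@]1(C)[C@H](OC(C)=O)C/C=C(/C)C#CI | intermediate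
21 | ten‑membered enyne diol (briarane bicyclo[8.4.0] carbocycle): C7–C8 bond formed, C8 carbinol as epimer mixture, 9‑OH free, Z‑C4=C5, C6≡C7 | CC(=O)O[C@H]1C[C@H](O[Si](C)(C)C(C)(C)C)[C@H](C)[C@@H]2[C@@H](O)C(O)C#C/C(C)=C\C[C@@H](OC(C)=O)[C@]21C | intermediate
22 | ten‑membered α‑hydroxy ynone (C8 ketone) | CC(=O)O[C@H]1C[C@H](O[Si](C)(C)C(C)(C)C)[C@H](C)[C@@H]2[C@@H](O)C(=O)C#C/C(C)=C\C[C@@H](OC(C)=O)[C@]21C | intermediate
23 | alkyne β‑hydroxy acid: C8 tertiary carbinol bearing CH(CH3)CO2H (C17, C18, C19), target configuration at C8 and C17 | CC(=O)O[C@H]1C[C@H](O[Si](C)(C)C(C)(C)C)[C@H](C)[C@@H]2[C@@H](O)[C@](O)([C@@H](C)C(=O)O)C#C/C(C)=C\C[C@@H](OC(C)=O)[C@]21C | intermediate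
24 | (4Z,6Z)‑diene β‑hydroxy acid | CC(=O)O[C@H]1C[C@H](O[Si](C)(C)C(C)(C)C)[C@H](C)[C@@H]2[C@@H](O)[C@](O)([C@@H](C)C(=O)O)/C=C\C(C)=C/C[C@@H](OC(C)=O)[C@]21C | intermediate
25 | 9‑deacetyl‑12‑O‑silyl target: 7,19‑γ‑lactone, 4‑OAc, Z‑C5=C6, free 8‑OH and 9‑OH | CC(=O)O[C@H]1C[C@H](O[Si](C)(C)C(C)(C)C)[C@H](C)[C@@H]2[C@@H](O)[C@@]3(O)[C@H](/C=C(/C)[C@H](OC(C)=O)C[C@@H](OC(C)=O)[C@]21C)OC(=O)[C@@H]3C | intermediate
26 | 12‑O‑tert‑butyldimethylsilyl ether of the target | CC(=O)O[C@H]1C[C@H](O[Si](C)(C)C(C)(C)C)[C@H](C)[C@@H]2[C@@H](OC(C)=O)[C@@]3(O)[C@H](/C=C(/C)[C@H](OC(C)=O)C[C@@H](OC(C)=O)[C@]21C)OC(=O)[C@@H]3C | intermediate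
27 | CNP0183630.2: (1R,2R,4R,5Z,7S,8S,9R,10S,11R,12S,14S,17R)‑2,4,9,14‑tetraacetoxy‑8,12‑dihydroxybriar‑5‑ene 7,19‑γ‑lactone | CC(=O)O[C@H]1C[C@H](O)[C@H](C)[C@@H]2[C@@H](OC(C)=O)[C@@]3(O)[C@H](/C=C(/C)[C@H](OC(C)=O)C[C@@H](OC(C)=O)[C@]21C)OC(=O)[C@@H]3C | target

**Step count**
Total: 22 steps. Longest linear sequence: 21 steps (1 → 2 → 4 → 7 → … → 27; the branch from 5 joins at step 4).

**Three steps most likely to fail**

Step 7 (C11 epimerisation). Enolisation may occur at C13 instead of C11, leaving 9 unchanged. The fallback sets out from 9. Exhaustive thermodynamic silylation (Me3SiCl, NaI, Et3N, MeCN, 40 °C) gives the tris(trimethylsilyl) C11=C12 enol ether F1. MeLi (THF, 0 °C) then releases the C11 lithium enolate regiospecifically (House method); it is protonated at −78 °C with 2,6‑di‑tert‑butylphenol, and dilute citric acid removes the two silyl ethers. This comes back to the route at 10.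

Step 16 (ten‑membered ring closure). The strained cyclic enyne may form slowly and oligomerise. The fallback sets out from 18. Diimide reduction (2‑nitrobenzenesulfonyl hydrazide, Et3N) of the iodoalkyne gives the (1Z,3Z)‑dienyl iodide F2. Acetonide cleavage as in step 14 gives the dienyl iodide diol F3, and TEMPO/NCS oxidation gives the dienyl iodide hydroxy aldehyde F4. The classical vinyl‑iodide Nozaki–Hiyama–Kishi closure (CrCl2, NiCl2 cat., THF/DMSO, high dilution) gives the ten‑membered dienyl diol F5, which carries no alkyne strain. MnO2 gives the cyclic hydroxy dienone F6, and the aldol of step 18 on F6 comes back to the route at 24, so step 19 is not needed.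

Step 20 (new acetoxylactonization). The medium‑ring π‑allyl may isomerise (E‑alkene), or acetate may be delivered to the wrong face. The fallback uses known chemistry and sets out from 24. Iodolactonization (I2, NaHCO3, MeCN, 0 °C) gives the 1,2‑adduct, the C6‑iodo γ‑lactone F7, with O7 and iodine anti. Pd(PPh3)4 (5 mol%) and CsOAc in THF then ionise the allylic iodide with inversion and deliver acetate to C4 anti to zerovalent‑palladium‑derived π‑allyl (net 1,3‑transposition with retention). This places O4 trans to O7, moves the alkene to C5=C6, and comes back to the route at 25.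

**Further compounds**
F1 | step 7 | tris(trimethylsilyl) C11=C12 enol ether of 9 (2‑O, 14‑O and enol 12‑O silylated) | C[Si](C)(C)O[C@H]1CC(O[Si](C)(C)C)=C(C)[C@H]([C@@H]2COC(C)(C)O2)[C@@]1(C)[C@H](O[Si](C)(C)C)CC=C
F2 | step 16 | (1Z,3Z)‑dienyl iodide: C≡C–I of 18 reduced to (Z)‑CH=CH–I | CC(=O)O[C@H]1C[C@H](O[Si](C)(C)C(C)(C)C)[C@H](C)[C@H]([C@@H]2COC(C)(C)O2)[C@@]1(C)[C@H](OC(C)=O)C/C=C(/C)\C=C/I
F3 | step 16 | dienyl iodide 8,9‑diol | CC(=O)O[C@H]1C[C@H](O[Si](C)(C)C(C)(C)C)[C@H](C)[C@H]([C@@H](O)CO)[C@@]1(C)[C@H](OC(C)=O)C/C=C(/C)\C=C/I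
F4 | step 16 | dienyl iodide α‑hydroxy aldehyde | CC(=O)O[C@H]1C[C@H](O[Si](C)(C)C(C)(C)C)[C@H](C)[C@H]([C@@H](O)C=O)[C@@]1(C)[C@H](OC(C)=O)C/C=C(/C)\C=C/I
F5 | step 16 | ten‑membered (4Z,6Z)‑dienyl 8,9‑diol (C8 epimer mixture) | CC(=O)O[C@H]1C[C@H](O[Si](C)(C)C(C)(C)C)[C@H](C)[C@@H]2[C@@H](O)C(O)/C=C\C(C)=C/C[C@@H](OC(C)=O)[C@]21C
F6 | step 16 | ten‑membered (4Z,6Z)‑α‑hydroxy dienone | CC(=O)O[C@H]1C[C@H](O[Si](C)(C)C(C)(C)C)[C@H](C)[C@@H]2[C@@H](O)C(=O)/C=C\C(C)=C/C[C@@H](OC(C)=O)[C@]21C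
F7 | step 20 | C6‑iodo γ‑lactone: 7,19‑lactone with iodine at C6 anti to O7, Z‑C4=C5 retained | CC(=O)O[C@H]1C[C@H](O[Si](C)(C)C(C)(C)C)[C@H](C)[C@@H]2[C@@H](O)[C@@]3(O)[C@H]([C@H](I)/C(C)=C\C[C@@H](OC(C)=O)[C@]21C)OC(=O)[C@@H]3C
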